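Everything rests on cutting the pyran ring of the chroman (O1, spiro C2, C3, C4, C4a, C8a) at C2=C3 and O1–C2: spiro C2 is the carbonyl carbon of (+)-nopinone, and C3–C4 is the acetyl group of an ortho-hydroxyacetophenone. One pyrrolidine-mediated Kabbe condensation forms both bonds, closes the pyranone ring and sets the spiro centre, with O1 entering anti to the gem-dimethyl bridge. The precursor is a 3-acetyl-4-hydroxy isovalerophenone whose 2- and 6-oxygens are benzylated, so only the phenol para to the isovaleryl group can cyclise; it is built without Lewis acids once benzyl ethers are present. Removal of the C4 carbonyl, hydrogenolysis and C8 formylation finish the route.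

Key step: step 7

Remark: reagents that deliver only a protecting group, a halogen or a one- or two-carbon unit are given with SMILES on the reagent line and carry no compound number. Chroman atoms are numbered O1 to C8a and pinane atoms C1 to C7, with the gem-dimethyl carbon as C6 and the CH2 bridge as C7; "anti" means on the side of C7.

Step 1
Reactants: 1 phloroglucinol; 2 isovaleryl chloride (3-methylbutanoyl chloride)
Product: 3 1-(2,4,6-trihydroxyphenyl)-3-methylbutan-1-one
Conditions: AlCl3 (4 equiv), PhNO2–CH2Cl2, 0 → 40 °C; then ice/aq. HCl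
Reagents that add atoms: none
Why: Friedel–Crafts C-acylation of the threefold activated ring, which should stop at the monoketone because the aluminium chelate of the product is strongly deactivated.

Step 2
Reactants: 3 1-(2,4,6-trihydroxyphenyl)-3-methylbutan-1-one
Product: 4 3,5-dihydroxy-4-(3-methylbutanoyl)phenyl 4-methylbenzenesulfonate
Conditions: TsCl (1.05 equiv), K2CO3 (1.2 equiv), acetone, 0 °C → rt
Reagents that add atoms: p-toluenesulfonyl chloride, Cc1ccc(cc1)S(=O)(=O)Cl
Why: O-Sulfonylation under mild base should go to the 4-hydroxyl, the only one that is not hydrogen-bonded to the ketone and the most acidic one (para to the acyl group), and a sulfonate is chosen because, unlike a silyl ether, it survives the carbonate alkylation that follows.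

Step 3
Reactants: 4 3,5-dihydroxy-4-(3-methylbutanoyl)phenyl 4-methylbenzenesulfonate
Product: 5 3,5-bis(benzyloxy)-4-(3-methylbutanoyl)phenyl 4-methylbenzenesulfonate
Conditions: BnBr (2.5 equiv), K2CO3 (3 equiv), n-Bu4NI (cat.), DMF, 60 °C
Reagents that add atoms: benzyl bromide, BrCc1ccccc1
Why: Williamson etherification of the two equivalent chelated phenols in DMF, with the sulfonate inert and the electron-poor ring disfavouring C-benzylation.

Step 4
Reactants: 5 3,5-bis(benzyloxy)-4-(3-methylbutanoyl)phenyl 4-methylbenzenesulfonate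
Product: 6 1-[2,6-bis(benzyloxy)-4-hydroxyphenyl]-3-methylbutan-1-one
Conditions: KOH (5 equiv), MeOH–THF–H2O, 60 °C; then aq. HCl to pH 4
Reagents that add atoms: none
Why: Hydroxide or methoxide attack at sulfur cleaves the aryl sulfonate (saponification, with the para-acyl phenoxide as leaving group) while aryl benzyl ethers and the hindered ketone are stable to base.

Step 5
Reactants: 6 1-[2,6-bis(benzyloxy)-4-hydroxyphenyl]-3-methylbutan-1-one
Product: 7 1-[2,6-bis(benzyloxy)-4-hydroxy-3-iodophenyl]-3-methylbutan-1-one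
Conditions: NIS (1.0 equiv), MeCN–CH2Cl2, −20 → 0 °C
Reagents that add atoms: N-iodosuccinimide, O=C1CCC(=O)N1I
Why: Electrophilic aromatic iodination of the phenol at one of its two equivalent ortho positions, the only ring C–H sites, with one equivalent at low temperature favouring the monoiodide because iodine lowers the nucleophilicity of the ring.

Step 6
Reactants: 7 1-[2,6-bis(benzyloxy)-4-hydroxy-3-iodophenyl]-3-methylbutan-1-one
Product: 9 1-[3-acetyl-2,6-bis(benzyloxy)-4-hydroxyphenyl]-3-methylbutan-1-one, via aryl enol ether 8 (not isolated)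
Conditions: Bu3Sn–C(OEt)=CH2 (1.3 equiv), PdCl2(PPh3)2 (5 mol%), 1,4-dioxane, 95 °C; then 1 M HCl, THF, rt
Reagents that add atoms: tributyl(1-ethoxyvinyl)stannane, CCCC[Sn](CCCC)(CCCC)C(=C)OCC; water, O
Why: Stille cross-coupling with a masked acetyl anion equivalent and mild acid hydrolysis of enol ether 8 install the C-acetyl group without the strong Lewis acids of a Fries or Friedel–Crafts acylation, which would cleave benzyl ethers ortho to a ketone.

Step 7
Reactants: 9 1-[3-acetyl-2,6-bis(benzyloxy)-4-hydroxyphenyl]-3-methylbutan-1-one; 10 (+)-nopinone, (1R,5S)-6,6-dimethylbicyclo[3.1.1]heptan-2-one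
Product: 14 (1R,2R,5S)-5',7'-bis(benzyloxy)-6,6-dimethyl-6'-(3-methylbutanoyl)spiro[bicyclo[3.1.1]heptane-2,2'-chroman]-4'-one (O1 anti to the gem-dimethyl bridge), via iminium ion 11 (not isolated), via Mannich base 12 (not isolated), via enone 13 (not isolated)
Conditions: pyrrolidine (1.0 equiv), butanoic acid (0.2 equiv), MeCN, 3 Å molecular sieves, 25 → 45 °C; quench with cold aq. NH4Cl once 13 is consumed
Reagents that add atoms: none
Why: Pyrrolidine condenses with 10 to iminium ion 11, the enol of the acetyl group of 9 adds to the iminium carbon in a Mannich-type step to give 12, and E1cB loss of pyrrolidine delivers enone 13 with the new C2=C3 bond. The phenol oxygen, held ortho to the enone carbonyl, then adds to trigonal C2 in a 6-endo-trig oxa-Michael closure that forms O1–C2 and the pyranone ring; the whole is a Kabbe condensation of a 2-hydroxyacetophenone with a cyclic ketone. The spiro stereocentre is set in this closure by substrate control: the C6 gem-dimethyl bridge, held in place by the C1 and C5 bridgeheads of nopinone, shields one face of C2, so O1 should enter from the side of the C7 bridge and C3 ends up syn to the gem-dimethyl bridge. Regioselectivity is secured because O1 is the only free phenol (the other oxygen ortho to the acetyl group is benzylated), and chemoselectivity because the isovaleryl carbonyl is screened on both faces by its two ortho benzyloxy groups and should neither condense nor form an enamine. Facial selectivity has to be kinetic, since the epimer with C3 anti to the bridge is expected to be the more stable one; the twisted isovaleryl group makes the phenoxide a poorer leaving group, and a temperature of at most 45 °C with work-up as soon as 13 has gone is meant to keep retro-Michael ring opening from equilibrating the centre.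

Step 8
Reactants: 14 (1R,2R,5S)-5',7'-bis(benzyloxy)-6,6-dimethyl-6'-(3-methylbutanoyl)spiro[bicyclo[3.1.1]heptane-2,2'-chroman]-4'-one
Product: 15 N'-[(1R,2R,5S)-5',7'-bis(benzyloxy)-6,6-dimethyl-6'-(3-methylbutanoyl)spiro[bicyclo[3.1.1]heptane-2,2'-chroman]-4'-ylidene]-4-methylbenzenesulfonohydrazide
Conditions: TsNHNH2 (1.5 equiv), PPTS (5 mol%), EtOH–THF, 45 °C
Reagents that add atoms: p-toluenesulfonohydrazide, Cc1ccc(cc1)S(=O)(=O)NN
Why: Hydrazone condensation should be selective for the planar ring ketone at C4, since the isovaleryl carbonyl is twisted out of the arene plane by its two ortho benzyloxy groups, which sit above and below the carbonyl carbon and block addition as in other 2,6-disubstituted aryl ketones.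

Step 9
Reactants: 15 tosylhydrazone of 14
Product: 17 1-[(1R,2R,5S)-5',7'-bis(benzyloxy)-6,6-dimethylspiro[bicyclo[3.1.1]heptane-2,2'-chroman]-6'-yl]-3-methylbutan-1-one, via N-boryl tosylhydrazine 16 (not isolated)
Conditions: catecholborane (2.5 equiv), CHCl3, 0 °C → rt; then NaOAc·3H2O (3 equiv), 60 °C
Reagents that add atoms: none
Why: Kabalka reduction, in which catecholborane delivers hydride to the C=N carbon to give 16 and acetate then triggers loss of p-toluenesulfinate and dinitrogen, leaves CH2 at C4 under nearly neutral conditions that should touch neither the spiro ether, the hindered ketone nor the benzyl ethers.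

Step 10
Reactants: 17 1-[(1R,2R,5S)-5',7'-bis(benzyloxy)-6,6-dimethylspiro[bicyclo[3.1.1]heptane-2,2'-chroman]-6'-yl]-3-methylbutan-1-one
Product: 18 1-[(1R,2R,5S)-5',7'-dihydroxy-6,6-dimethylspiro[bicyclo[3.1.1]heptane-2,2'-chroman]-6'-yl]-3-methylbutan-1-one
Conditions: H2 (1 atm), 10% Pd/C, EtOAc, rt
Reagents that add atoms: none
Why: Hydrogenolysis of the two aryl benzyl ethers over Pd/C is neutral, so the acid-sensitive tertiary pinanyl aryl ether and the cyclobutane are left alone, and the ketone ends up as a doubly hydrogen-bonded acylphloroglucinol carbonyl that resists reduction.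

Step 11
Reactants: 18 1-[(1R,2R,5S)-5',7'-dihydroxy-6,6-dimethylspiro[bicyclo[3.1.1]heptane-2,2'-chroman]-6'-yl]-3-methylbutan-1-one
Product: 20 Euglobal G3, (1R,2R,5S)-5',7'-dihydroxy-6,6-dimethyl-6'-(3-methylbutanoyl)spiro[bicyclo[3.1.1]heptane-2,2'-chromane]-8'-carbaldehyde, via hydroxymethyl phenol 19 (not isolated)
Conditions: MgCl2 (4 equiv), Et3N (8 equiv), (CH2O)n (10 equiv), THF, reflux; then cold dilute HCl
Reagents that add atoms: paraformaldehyde (reacts as formaldehyde), C=O
Why: Casnati–Skattebøl ortho-formylation, in which the magnesium phenoxide of the 7-hydroxyl delivers formaldehyde to C8, the only unsubstituted ring carbon, to give 19 and a second formaldehyde oxidises 19 to the aldehyde by hydride transfer, runs under basic conditions that spare the pinanyl aryl ether.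

Compound list
1 | phloroglucinol (benzene-1,3,5-triol) | Oc1cc(O)cc(O)c1 | starting material
2 | isovaleryl chloride (3-methylbutanoyl chloride) | CC(C)CC(=O)Cl | starting material
3 | 1-(2,4,6-trihydroxyphenyl)-3-methylbutan-1-one | CC(C)CC(=O)c1c(O)cc(O)cc1O | intermediate
4 | 3,5-dihydroxy-4-(3-methylbutanoyl)phenyl 4-methylbenzenesulfonate | CC(C)CC(=O)c1c(O)cc(OS(=O)(=O)c2ccc(C)cc2)cc1O | intermediate
5 | 3,5-bis(benzyloxy)-4-(3-methylbutanoyl)phenyl 4-methylbenzenesulfonate | CC(C)CC(=O)c1c(OCc2ccccc2)cc(OS(=O)(=O)c2ccc(C)cc2)cc1OCc1ccccc1 | intermediate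
6 | 1-[2,6-bis(benzyloxy)-4-hydroxyphenyl]-3-methylbutan-1-one | CC(C)CC(=O)c1c(OCc2ccccc2)cc(O)cc1OCc1ccccc1 | intermediate
7 | 1-[2,6-bis(benzyloxy)-4-hydroxy-3-iodophenyl]-3-methylbutan-1-one | CC(C)CC(=O)c1c(OCc2ccccc2)cc(O)c(I)c1OCc1ccccc1 | intermediate
8 | 1-[2,6-bis(benzyloxy)-3-(1-ethoxyvinyl)-4-hydroxyphenyl]-3-methylbutan-1-one (aryl enol ether) | CCOC(=C)c1c(O)cc(OCc2ccccc2)c(C(=O)CC(C)C)c1OCc1ccccc1 | intermediate (not isolated)
9 | 1-[3-acetyl-2,6-bis(benzyloxy)-4-hydroxyphenyl]-3-methylbutan-1-one (precursor of the key step) | CC(C)CC(=O)c1c(OCc2ccccc2)cc(O)c(C(C)=O)c1OCc1ccccc1 | intermediate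
10 | (+)-nopinone, (1R,5S)-6,6-dimethylbicyclo[3.1.1]heptan-2-one | O=C1CC[C@H]2C[C@@H]1C2(C)C | starting material
11 | 1-[(1R,5S)-6,6-dimethylbicyclo[3.1.1]heptan-2-ylidene]pyrrolidinium butanoate (iminium ion) | C1CC[N+](C1)=C1CC[C@H]2C[C@@H]1C2(C)C.CCCC(=O)[O-] | intermediate (not isolated)
12 | 1-[2,6-bis(benzyloxy)-4-hydroxy-3-{2-[(1R,5S)-6,6-dimethyl-2-(pyrrolidin-1-yl)bicyclo[3.1.1]heptan-2-yl]acetyl}phenyl]-3-methylbutan-1-one (Mannich base; CH2 expected anti to the gem-dimethyl bridge, centre lost again on elimination) | CC(C)CC(=O)c1c(OCc2ccccc2)cc(O)c(C(=O)C[C@@]2(N3CCCC3)CC[C@H]3C[C@@H]2C3(C)C)c1OCc1ccccc1 | intermediate (not isolated)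
13 | 1-[2,6-bis(benzyloxy)-3-{2-[(1R,5S)-6,6-dimethylbicyclo[3.1.1]heptan-2-ylidene]acetyl}-4-hydroxyphenyl]-3-methylbutan-1-one (enone; alkene geometry not fixed) | CC(C)CC(=O)c1c(OCc2ccccc2)cc(O)c(C(=O)C=C2CC[C@H]3C[C@@H]2C3(C)C)c1OCc1ccccc1 | intermediate (not isolated)
14 | (1R,2R,5S)-5',7'-bis(benzyloxy)-6,6-dimethyl-6'-(3-methylbutanoyl)spiro[bicyclo[3.1.1]heptane-2,2'-chroman]-4'-one; O1 anti to the gem-dimethyl bridge (product of the key step) | CC(C)CC(=O)c1c(OCc2ccccc2)cc2c(c1OCc1ccccc1)C(=O)C[C@@]1(CC[C@H]3C[C@@H]1C3(C)C)O2 | intermediate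
15 | tosylhydrazone of 14 at C4 (C=N geometry not fixed) | CC(C)CC(=O)c1c(OCc2ccccc2)cc2c(c1OCc1ccccc1)C(=NNS(=O)(=O)c1ccc(C)cc1)C[C@@]1(CC[C@H]3C[C@@H]1C3(C)C)O2 | intermediate
16 | N-(1,3,2-benzodioxaborol-2-yl) tosylhydrazine from hydride addition to C4 of 15 (C4 configuration not fixed, centre lost in the same step) | CC(C)CC(=O)c1c(OCc2ccccc2)cc2c(c1OCc1ccccc1)C(N(NS(=O)(=O)c1ccc(C)cc1)B1Oc3ccccc3O1)C[C@@]1(CC[C@H]3C[C@@H]1C3(C)C)O2 | intermediate (not isolated)
17 | 1-[(1R,2R,5S)-5',7'-bis(benzyloxy)-6,6-dimethylspiro[bicyclo[3.1.1]heptane-2,2'-chroman]-6'-yl]-3-methylbutan-1-one | CC(C)CC(=O)c1c(OCc2ccccc2)cc2c(c1OCc1ccccc1)CC[C@@]1(CC[C@H]3C[C@@H]1C3(C)C)O2 | intermediate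
18 | 1-[(1R,2R,5S)-5',7'-dihydroxy-6,6-dimethylspiro[bicyclo[3.1.1]heptane-2,2'-chroman]-6'-yl]-3-methylbutan-1-one | CC(C)CC(=O)c1c(O)cc2c(c1O)CC[C@@]1(CC[C@H]3C[C@@H]1C3(C)C)O2 | intermediate
19 | 1-[(1R,2R,5S)-5',7'-dihydroxy-8'-(hydroxymethyl)-6,6-dimethylspiro[bicyclo[3.1.1]heptane-2,2'-chroman]-6'-yl]-3-methylbutan-1-one | CC(C)CC(=O)c1c(O)c(CO)c2c(c1O)CC[C@@]1(CC[C@H]3C[C@@H]1C3(C)C)O2 | intermediate (not isolated)
20 | Euglobal G3, (1R,2R,5S)-5',7'-dihydroxy-6,6-dimethyl-6'-(3-methylbutanoyl)spiro[bicyclo[3.1.1]heptane-2,2'-chromane]-8'-carbaldehyde | CC(C)CC(=O)c1c(O)c(C=O)c2c(c1O)CC[C@@]1(CC[C@H]3C[C@@H]1C3(C)C)O2 | target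

Total step count: 11. Longest linear sequence: 11 steps, from 1 to 20; nopinone 10 enters at step 7 as purchased.

Steps most likely to fail

Step 7. The spiro centre may form with poor facial selectivity or drift towards the other epimer through reversible ring opening, and condensation at the hindered nopinone carbonyl may be slow. The fallback sets out from phenol 6 and builds the same ring by cycloaddition, without a C4 carbonyl. Ortho-formylation of 6 (MgCl2, Et3N, paraformaldehyde, THF, reflux) would give 2,4-bis(benzyloxy)-6-hydroxy-3-(3-methylbutanoyl)benzaldehyde F1. Reduction of the aldehyde (NaBH4, MeOH, 0 °C) would give the salicyl alcohol 1-[2,6-bis(benzyloxy)-4-hydroxy-3-(hydroxymethyl)phenyl]-3-methylbutan-1-one F2. Heating F2 with an excess of (−)-β-pinene (C=C1CC[C@H]2C[C@@H]1C2(C)C; toluene, sealed tube, 150–170 °C) should expel water to the ortho-quinone methide F3, which the alkene traps in an inverse-electron-demand hetero-Diels–Alder reaction. O1 bonds to pinene C2 from the face anti to the gem-dimethyl bridge and the product is 17. The route is rejoined at 17 and steps 5 to 9 fall away.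

Step 8. Discrimination between the two aryl ketones may be incomplete, or the warm, weakly acidic condensation may open the chromanone by retro-oxa-Michael reaction and scramble the spiro centre. The fallback sets out from 14 and removes the carbonyl by reduction and hydrogenolysis. The bulky hydride LiBH(sec-Bu)3 (THF, −78 → 0 °C) should reach only the unshielded ring ketone and give the chroman-4-ol F4 (either C4 epimer). Hydrogenation of F4 (H2, 10% Pd/C, EtOAc with a little AcOH, rt) would cleave both benzyl ethers and the benzylic C4–O bond of the resulting ortho-hydroxybenzyl alcohol in one operation. This gives 18, where the route is rejoined with steps 8 to 10 replaced.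

Step 11. C–C bond formation at C8 may be slow or incomplete because the ortho acyl group ties up magnesium and lowers the nucleophilicity of the phenoxide, and 19 may condense with a second arene instead of being oxidised. The fallback sets out from 17 and formylates before deprotection. Vilsmeier–Haack reaction on the fully protected ring (POCl3, DMF, 0 °C → rt) would pass through the aryl iminium chloride F5. Hydrolysis with aqueous NaOAc would give the 8'-carbaldehyde F6. Hydrogenolysis of the benzyl ethers (H2, 10% Pd/C, EtOAc, rt, stopped after two equivalents of hydrogen) would then give 20, so the fallback comes back at the target.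

Further compounds
F1 | step 7 | 2,4-bis(benzyloxy)-6-hydroxy-3-(3-methylbutanoyl)benzaldehyde | CC(C)CC(=O)c1c(OCc2ccccc2)cc(O)c(C=O)c1OCc1ccccc1
F2 | step 7 | 1-[2,6-bis(benzyloxy)-4-hydroxy-3-(hydroxymethyl)phenyl]-3-methylbutan-1-one | CC(C)CC(=O)c1c(OCc2ccccc2)cc(O)c(CO)c1OCc1ccccc1
F3 | step 7 | 3,5-bis(benzyloxy)-6-methylidene-4-(3-methylbutanoyl)cyclohexa-2,4-dien-1-one (ortho-quinone methide, not isolated) | CC(C)CC(=O)C1=C(OCc2ccccc2)C(=C)C(=O)C=C1OCc1ccccc1
F4 | step 8 | 1-[(1R,2R,5S)-5',7'-bis(benzyloxy)-4'-hydroxy-6,6-dimethylspiro[bicyclo[3.1.1]heptane-2,2'-chroman]-6'-yl]-3-methylbutan-1-one (C4' configuration not fixed) | CC(C)CC(=O)c1c(OCc2ccccc2)cc2c(c1OCc1ccccc1)C(O)C[C@@]1(CC[C@H]3C[C@@H]1C3(C)C)O2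
F5 | step 11 | N-{[(1R,2R,5S)-5',7'-bis(benzyloxy)-6,6-dimethyl-6'-(3-methylbutanoyl)spiro[bicyclo[3.1.1]heptane-2,2'-chroman]-8'-yl]methylidene}-N-methylmethanaminium chloride (not isolated) | CC(C)CC(=O)c1c(OCc2ccccc2)c(C=[N+](C)C)c2c(c1OCc1ccccc1)CC[C@@]1(CC[C@H]3C[C@@H]1C3(C)C)O2.[Cl-]
F6 | step 11 | (1R,2R,5S)-5',7'-bis(benzyloxy)-6,6-dimethyl-6'-(3-methylbutanoyl)spiro[bicyclo[3.1.1]heptane-2,2'-chromane]-8'-carbaldehyde | CC(C)CC(=O)c1c(OCc2ccccc2)c(C=O)c2c(c1OCc1ccccc1)CC[C@@]1(CC[C@H]3C[C@@H]1C3(C)C)O2
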